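**Retrosynthetic overview**
1. Feature: both n-propyl groups sit at C6 of their ring (ring A C6 and ring B C6). Each lies next to the C1 that carries that ring's carbonyl carbon, so the two aryl–alkyl bonds are of one kind and are cut together.
2. The target comes by global hydrogenation from the tetrabenzyl bis-(E)-propenyl depside. That depside comes by a twofold Suzuki–Miyaura coupling from the ring A C6 triflate / ring B C6 bromide depside and two propenyltrifluoroborates.
3. The depside C(=O)–O bond to ring B O3 is cut to a ring A acid and a ring B C3 phenol. The acid comes from 5-methoxyresorcinol by formylation, benzylation of the para hydroxyl, triflation of the last hydroxyl and oxidation.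
4. The ring B phenol comes from 4-bromo-2,6-difluorobenzaldehyde. The fluorides become benzyl ethers and the formyl group becomes the central oxygen. Iodination and iodine–magnesium exchange then bring in the benzyl ester next to bromine.
5. No ring is formed in the route, because both benzene rings are bought. The target has no stereocentre.

Key step: step 12

Remark: in each ring C1 is the carbon bearing the carbonyl group, and the depside oxygen is O3 of ring B.

**Step 1**
Reactants: 1 5-methoxyresorcinol (5-methoxybenzene-1,3-diol)
Product: 3 2,4-dihydroxy-6-methoxybenzaldehyde, via iminium chloride 2 (not isolated)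
Conditions: POCl3 (1.2 equiv), DMF (1.5 equiv), EtOAc, 0 °C → rt; then H2O, 50 °C
Reagents that add atoms: N,N-dimethylformamide, CN(C)C=O (formyl carbon); water, O (aldehyde oxygen); phosphoryl chloride, O=P(Cl)(Cl)Cl (only the chloride of 2)
Why: Vilsmeier–Haack formylation of a phloroglucinol-type ring is fast, and attack para to a free hydroxyl at either of the two equivalent carbons between OH and OMe should outweigh attack at the single carbon between the two hydroxyls, the minor isomer being removed by chromatography.

**Step 2**
Reactants: 3 2,4-dihydroxy-6-methoxybenzaldehyde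
Product: 4 4-(benzyloxy)-2-hydroxy-6-methoxybenzaldehyde
Conditions: BnBr (1.05 equiv), K2CO3 (1.1 equiv), acetone, rt → 40 °C
Reagents that add atoms: benzyl bromide, BrCc1ccccc1
Why: Williamson etherification is selective because the hydroxyl para to the formyl group is the more acidic one, whereas the ortho hydroxyl is tied up in a hydrogen bond to the aldehyde oxygen.

**Step 3**
Reactants: 4 4-(benzyloxy)-2-hydroxy-6-methoxybenzaldehyde
Product: 5 5-(benzyloxy)-2-formyl-3-methoxyphenyl trifluoromethanesulfonate
Conditions: Tf2O (1.2 equiv), pyridine (3 equiv), CH2Cl2, 0 °C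
Reagents that add atoms: trifluoromethanesulfonic anhydride, O=S(=O)(OS(=O)(=O)C(F)(F)F)C(F)(F)F
Why: O-sulfonylation of the remaining chelated phenol by the very electrophilic anhydride is standard for salicylaldehydes, and neither the benzyl ether nor the aldehyde reacts under these conditions.

**Step 4**
Reactants: 5 5-(benzyloxy)-2-formyl-3-methoxyphenyl trifluoromethanesulfonate
Product: 6 4-(benzyloxy)-2-methoxy-6-(trifluoromethylsulfonyloxy)benzoic acid
Conditions: NaClO2 (2 equiv), NaH2PO4 (2 equiv), 2-methyl-2-butene (10 equiv), t-BuOH–THF–H2O, rt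
Reagents that add atoms: sodium chlorite, [Na+].[O-]Cl=O
Why: Pinnick oxidation works in weakly acidic medium on hindered 2,6-disubstituted benzaldehydes, leaves the aryl triflate and the benzyl ether alone, and the excess alkene intercepts hypochlorous acid before it can chlorinate the ring.

**Step 5**
Reactants: 7 4-bromo-2,6-difluorobenzaldehyde
Product: 8 2,6-bis(benzyloxy)-4-bromobenzaldehyde
Conditions: BnOH (2.3 equiv), NaH (2.2 equiv), THF, 0 °C → 50 °C
Reagents that add atoms: benzyl alcohol, OCc1ccccc1
Why: Twofold nucleophilic aromatic substitution (addition–elimination) should succeed since each fluorine lies ortho to the formyl group that stabilises the anionic sigma-adduct and fluoride departs far faster than the para bromide, the same exchange being routine for this aldehyde and methoxide.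

**Step 6**
Reactants: 8 2,6-bis(benzyloxy)-4-bromobenzaldehyde
Product: 10 2,6-bis(benzyloxy)-4-bromophenol, via aryl formate 9 (not isolated)
Conditions: mCPBA (1.5 equiv), CH2Cl2, 0 °C → rt; then K2CO3 (0.2 equiv), MeOH, rt, N2
Reagents that add atoms: 3-chloroperoxybenzoic acid, O=C(OO)c1cccc(Cl)c1
Why: Baeyer–Villiger oxidation of an aldehyde flanked by two alkoxy groups proceeds by migration of the electron-rich aryl group (Dakin-type outcome), and mild methanolysis of the formate frees the central phenol while bromide and benzyl ethers are untouched.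

**Step 7**
Reactants: 10 2,6-bis(benzyloxy)-4-bromophenol
Product: 11 [2,6-bis(benzyloxy)-4-bromophenoxy](tert-butyl)dimethylsilane
Conditions: TBSCl (1.3 equiv), imidazole (2.5 equiv), DMF, rt → 40 °C
Reagents that add atoms: tert-butyldimethylsilyl chloride, CC(C)(C)[Si](C)(C)Cl
Why: Imidazole-promoted silylation, known for 2,6-dialkoxyphenols, masks the central oxygen by a group that is orthogonal to benzyl and tolerates electrophilic iodination and Grignard reagents.

**Step 8**
Reactants: 11 [2,6-bis(benzyloxy)-4-bromophenoxy](tert-butyl)dimethylsilane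
Product: 12 [2,6-bis(benzyloxy)-4-bromo-3-iodophenoxy](tert-butyl)dimethylsilane
Conditions: NIS (1.05 equiv), TFA (0.2 equiv), MeCN, 0 °C → rt, dark
Reagents that add atoms: N-iodosuccinimide, O=C1CCC(=O)N1I
Why: Electrophilic aromatic iodination can only take place at the two equivalent free ring positions, each ortho to one benzyloxy group and para to the other and far more activated than the benzyl phenyl rings, and one equivalent of NIS should stop at the monoiodide.

**Step 9**
Reactants: 12 [2,6-bis(benzyloxy)-4-bromo-3-iodophenoxy](tert-butyl)dimethylsilane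
Product: 14 benzyl 2,4-bis(benzyloxy)-6-bromo-3-[(tert-butyldimethylsilyl)oxy]benzoate, via arylmagnesium chloride 13 (not isolated)
Conditions: i-PrMgCl·LiCl (1.1 equiv), THF, −25 °C; then ClCO2Bn (1.5 equiv), −25 → 0 °C
Reagents that add atoms: benzyl chloroformate, O=C(Cl)OCc1ccccc1; isopropylmagnesium chloride, CC(C)[Mg]Cl (only the MgCl of 13)
Why: Iodine–magnesium exchange is much faster at C–I than at C–Br and is helped by the flanking bromine and benzyloxy groups, the ortho-bromoarylmagnesium holds below 0 °C, and its acylation by the chloroformate gives a hindered benzyl ester that resists a second addition.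

**Step 10**
Reactants: 14 benzyl 2,4-bis(benzyloxy)-6-bromo-3-[(tert-butyldimethylsilyl)oxy]benzoate
Product: 15 benzyl 2,4-bis(benzyloxy)-6-bromo-3-hydroxybenzoate
Conditions: TBAF (1.1 equiv), AcOH (1.1 equiv), THF, 0 °C
Reagents that add atoms: none
Why: Fluoride-induced desilylation driven by the strong Si–F bond frees the C3 phenol quickly, and buffering by AcOH keeps the benzyl ester and the aryl bromide safe.

**Step 11**
Reactants: 6 4-(benzyloxy)-2-methoxy-6-(trifluoromethylsulfonyloxy)benzoic acid; 15 benzyl 2,4-bis(benzyloxy)-6-bromo-3-hydroxybenzoate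
Product: 17 benzyl 2,4-bis(benzyloxy)-6-bromo-3-{[4-(benzyloxy)-2-methoxy-6-(trifluoromethylsulfonyloxy)benzoyl]oxy}benzoate, via acid chloride 16 (not isolated)
Conditions: 6, (COCl)2 (1.5 equiv), DMF (cat.), CH2Cl2, 0 °C → rt, evaporate; then 15, Et3N (2 equiv), DMAP (0.3 equiv), CH2Cl2, rt → 40 °C
Reagents that add atoms: oxalyl chloride, O=C(Cl)C(=O)Cl (only the chlorine of 16)
Why: Acylation of a phenol by an acid chloride under nucleophilic catalysis by DMAP (acylpyridinium transfer) is the usual answer to hindered depside bonds, and the weak amine base avoids a free phenoxide that could attack the triflate sulfur.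

**Step 12**
Reactants: 17 benzyl 2,4-bis(benzyloxy)-6-bromo-3-{[4-(benzyloxy)-2-methoxy-6-(trifluoromethylsulfonyloxy)benzoyl]oxy}benzoate; 18 potassium (E)-prop-1-enyltrifluoroborate (3 equiv)
Product: 19 benzyl 2,4-bis(benzyloxy)-3-{[4-(benzyloxy)-2-methoxy-6-((E)-prop-1-enyl)benzoyl]oxy}-6-((E)-prop-1-enyl)benzoate
Conditions: Pd(OAc)2 (5 mol%), 2-dicyclohexylphosphino-2',6'-dimethoxybiphenyl (10 mol%), K3PO4 (4 equiv), toluene–H2O (5:1), degassed, 80 °C
Reagents that add atoms: none
Why: Pd(OAc)2 is reduced in the flask to a zerovalent palladium–monophosphine complex, which inserts into the ring B C6–Br bond and the ring A C6–OSO2CF3 bond, both made more electrophilic by the carbonyl-bearing C1 beside them. Aqueous K3PO4 slowly hydrolyses 18 to the propenylboronic acid, which transmetalates to each arylpalladium species, and reductive elimination forms the ring A C6–C and ring B C6–C bonds with retention of the E geometry. The closest known reaction type is the Suzuki–Miyaura coupling of potassium alkenyltrifluoroborates with aryl bromides and aryl triflates, used here twice on one substrate. No ring is closed and no stereocentre is created, and the alkene geometry is erased in step 13. The step needs full conversion at both C–X bonds while the depside ester, the benzyl ester and the S–O bond of the triflate outlast the base: the depside carbonyl is screened by the ring A C2 methoxy and C6 substituent and by the benzyloxy groups at ring B C2 and C4, the benzyl ester is flanked at C2 and C6, and the two-phase medium keeps the hydroxide concentration low. An alkenyl boron partner is chosen because, once on palladium, it cannot lose a beta-hydride as a propyl group next to an ortho carbonyl would.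

**Step 13**
Reactants: 19 benzyl 2,4-bis(benzyloxy)-3-{[4-(benzyloxy)-2-methoxy-6-((E)-prop-1-enyl)benzoyl]oxy}-6-((E)-prop-1-enyl)benzoate
Product: 20 2,4-dihydroxy-3-[(4-hydroxy-2-methoxy-6-propylbenzoyl)oxy]-6-propylbenzoic acid (target)
Conditions: H2 (1 atm), 10% Pd/C, EtOAc–THF, rt
Reagents that add atoms: none
Why: Heterogeneous catalytic hydrogenation saturates both styrene-type double bonds and hydrogenolyses the three benzyl ethers and the benzyl ester in one operation, while the aryl ester, the methyl ether and the arenes are inert and the neutral aprotic medium disfavours acyl migration to the neighbouring phenols.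

**Compound list**
1 | 5-methoxybenzene-1,3-diol (5-methoxyresorcinol) | COc1cc(O)cc(O)c1 | starting material
2 | [(2,4-dihydroxy-6-methoxyphenyl)methylidene]dimethylammonium chloride | C[N+](C)=Cc1c(O)cc(O)cc1OC.[Cl-] | intermediate
3 | 2,4-dihydroxy-6-methoxybenzaldehyde | COc1cc(O)cc(O)c1C=O | intermediate
4 | 4-(benzyloxy)-2-hydroxy-6-methoxybenzaldehyde | COc1cc(OCc2ccccc2)cc(O)c1C=O | intermediate
5 | 5-(benzyloxy)-2-formyl-3-methoxyphenyl trifluoromethanesulfonate | COc1cc(OCc2ccccc2)cc(OS(=O)(=O)C(F)(F)F)c1C=O | intermediate
6 | 4-(benzyloxy)-2-methoxy-6-(trifluoromethylsulfonyloxy)benzoic acid | COc1cc(OCc2ccccc2)cc(OS(=O)(=O)C(F)(F)F)c1C(=O)O | intermediate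
7 | 4-bromo-2,6-difluorobenzaldehyde | O=Cc1c(F)cc(Br)cc1F | starting material
8 | 2,6-bis(benzyloxy)-4-bromobenzaldehyde | O=Cc1c(OCc2ccccc2)cc(Br)cc1OCc1ccccc1 | intermediate
9 | 2,6-bis(benzyloxy)-4-bromophenyl formate | O=COc1c(OCc2ccccc2)cc(Br)cc1OCc1ccccc1 | intermediate
10 | 2,6-bis(benzyloxy)-4-bromophenol | Oc1c(OCc2ccccc2)cc(Br)cc1OCc1ccccc1 | intermediate
11 | [2,6-bis(benzyloxy)-4-bromophenoxy](tert-butyl)dimethylsilane | CC(C)(C)[Si](C)(C)Oc1c(OCc2ccccc2)cc(Br)cc1OCc1ccccc1 | intermediate
12 | [2,6-bis(benzyloxy)-4-bromo-3-iodophenoxy](tert-butyl)dimethylsilane | CC(C)(C)[Si](C)(C)Oc1c(OCc2ccccc2)cc(Br)c(I)c1OCc1ccccc1 | intermediate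
13 | {2,4-bis(benzyloxy)-6-bromo-3-[(tert-butyldimethylsilyl)oxy]phenyl}magnesium chloride | CC(C)(C)[Si](C)(C)Oc1c(OCc2ccccc2)cc(Br)c([Mg]Cl)c1OCc1ccccc1 | intermediate
14 | benzyl 2,4-bis(benzyloxy)-6-bromo-3-[(tert-butyldimethylsilyl)oxy]benzoate | CC(C)(C)[Si](C)(C)Oc1c(OCc2ccccc2)cc(Br)c(C(=O)OCc2ccccc2)c1OCc1ccccc1 | intermediate
15 | benzyl 2,4-bis(benzyloxy)-6-bromo-3-hydroxybenzoate | Oc1c(OCc2ccccc2)cc(Br)c(C(=O)OCc2ccccc2)c1OCc1ccccc1 | intermediate
16 | 4-(benzyloxy)-2-methoxy-6-(trifluoromethylsulfonyloxy)benzoyl chloride | COc1cc(OCc2ccccc2)cc(OS(=O)(=O)C(F)(F)F)c1C(=O)Cl | intermediate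
17 | benzyl 2,4-bis(benzyloxy)-6-bromo-3-{[4-(benzyloxy)-2-methoxy-6-(trifluoromethylsulfonyloxy)benzoyl]oxy}benzoate | COc1cc(OCc2ccccc2)cc(OS(=O)(=O)C(F)(F)F)c1C(=O)Oc1c(OCc2ccccc2)cc(Br)c(C(=O)OCc2ccccc2)c1OCc1ccccc1 | intermediate
18 | potassium (E)-prop-1-enyltrifluoroborate | C/C=C/[B-](F)(F)F.[K+] | starting material
19 | benzyl 2,4-bis(benzyloxy)-3-{[4-(benzyloxy)-2-methoxy-6-((E)-prop-1-enyl)benzoyl]oxy}-6-((E)-prop-1-enyl)benzoate | C/C=C/c1cc(OCc2ccccc2)cc(OC)c1C(=O)Oc1c(OCc2ccccc2)cc(/C=C/C)c(C(=O)OCc2ccccc2)c1OCc1ccccc1 | intermediate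
20 | 2,4-dihydroxy-3-[(4-hydroxy-2-methoxy-6-propylbenzoyl)oxy]-6-propylbenzoic acid | CCCc1cc(O)cc(OC)c1C(=O)Oc1c(O)cc(CCC)c(C(=O)O)c1O | target

**Totals**
Total step count: 13.
Longest linear sequence: 9 steps (steps 5–13, from 7).

**Steps most likely to fail**

Step 12 (twofold coupling).
- What may go wrong: the sequence may stall after the first coupling. The triflyl group may be lost by S–O hydrolysis before palladium inserts. The aqueous base may cleave the depside ester at 80 °C.
- Fallback: the couplings are moved to the fragments and the ester bond is made last. It sets out from 5 and 15 and comes back at 19.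
- Aldehyde 5 is coupled with 18 under the catalyst system of step 12 to give 4-(benzyloxy)-2-methoxy-6-[(E)-prop-1-enyl]benzaldehyde F1. Pinnick oxidation in the presence of a large excess of 2-methyl-2-butene gives 4-(benzyloxy)-2-methoxy-6-[(E)-prop-1-enyl]benzoic acid F2.
- Phenol 15 is coupled with 18 in the same way to give benzyl 2,4-bis(benzyloxy)-3-hydroxy-6-[(E)-prop-1-enyl]benzoate F3.
- F2 is converted under neutral conditions by 1-chloro-N,N,2-trimethylprop-1-en-1-amine into 4-(benzyloxy)-2-methoxy-6-[(E)-prop-1-enyl]benzoyl chloride F4. This acylates F3 (Et3N, DMAP, CH2Cl2) to give 19.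

Step 11 (depside bond).
- What may go wrong: acyl transfer may be very slow because both partners carry two ortho substituents. That would leave time for hydrolysis of the acid chloride or for triflyl transfer to the phenol oxygen.
- Fallback: an acid-mediated acylium pathway replaces base-mediated addition–elimination. It sets out from 6 (together with 15) and comes back at 17.
- Acid 6, phenol 15 and trifluoroacetic anhydride are stirred in toluene at rt. This forms 4-(benzyloxy)-2-methoxy-6-(trifluoromethylsulfonyloxy)benzoic trifluoroacetic anhydride F5.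
- F5 ionises to a linear acylium ion stabilised by the ortho methoxy and para benzyloxy groups. That ion is small enough to reach the crowded ring B O3 and gives 17.

Step 9 (carboxyl introduction).
- What may go wrong: the ortho-bromoarylmagnesium may lose magnesium halide to an aryne on warming. It may also be protonated before the crowded carbon is acylated.
- Fallback: transition-metal carbonylation replaces organomagnesium chemistry. It sets out from 12 and comes back at 14.
- Iodide 12 is heated with PdCl2(PPh3)2, CO (balloon to 5 bar), BnOH and Et3N in DMF at 70 °C. Zerovalent palladium inserts into C–I in preference to C–Br, CO inserts, and benzyl alcohol cleaves the acylpalladium species to give 14 directly. No new compound arises (F0).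

**Further compounds**
F1 | step 12 | 4-(benzyloxy)-2-methoxy-6-[(E)-prop-1-enyl]benzaldehyde | C/C=C/c1cc(OCc2ccccc2)cc(OC)c1C=O
F2 | step 12 | 4-(benzyloxy)-2-methoxy-6-[(E)-prop-1-enyl]benzoic acid | C/C=C/c1cc(OCc2ccccc2)cc(OC)c1C(=O)O
F3 | step 12 | benzyl 2,4-bis(benzyloxy)-3-hydroxy-6-[(E)-prop-1-enyl]benzoate | C/C=C/c1cc(OCc2ccccc2)c(O)c(OCc2ccccc2)c1C(=O)OCc1ccccc1
F4 | step 12 | 4-(benzyloxy)-2-methoxy-6-[(E)-prop-1-enyl]benzoyl chloride | C/C=C/c1cc(OCc2ccccc2)cc(OC)c1C(=O)Cl
F5 | step 11 | 4-(benzyloxy)-2-methoxy-6-(trifluoromethylsulfonyloxy)benzoic trifluoroacetic anhydride | COc1cc(OCc2ccccc2)cc(OS(=O)(=O)C(F)(F)F)c1C(=O)OC(=O)C(F)(F)F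
F0 | step 9 | none | none
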